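**Strategy**

Everything rests on cutting ring C (the pyranone) at C3–C4 and at O1–C8a. This turns ring A into a 1,3-dielectrophile, a 2-fluorobenzoyl chloride that already carries the C5 methoxy, C7 oxygen and C8 lavandulyl groups, and the B-ring acetophenone into a C3/O1 1,3-dinucleophile. In one pot the ketone enolate is C-acylated (C3–C4) and the diketonate oxygen then displaces fluoride at C8a (O1–C8a), closing ring C as a flavone. The step exploits the ortho relation of the C4 carbonyl to C8a and the meta position of the C5 and C7 oxygens, which leaves C8a electrophilic. Copper hydride reduction then sets C2; an Evans alkylation sets the side-chain centre.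

Key step: step 10

Assumption: the five starting materials are taken as purchasable, and (S)-DTBM-SEGPHOS is taken to deliver hydride to the face of C2 that gives 2S; if a trial run shows the opposite sense, the (R)-ligand is used and nothing else changes.

**Route**

Step 1
Reactants: 1 (4S)-4-benzyl-1,3-oxazolidin-2-one; 2 3-methylbut-2-enoyl chloride
Product: 3 (4S)-4-benzyl-3-(3-methylbut-2-enoyl)-1,3-oxazolidin-2-one
Conditions: n-BuLi, THF, −78 °C; then 2, −78 to 0 °C
Reagents that add atoms: none
Why: N-acylation of the lithiated oxazolidinone by the acid chloride is the standard way to an Evans imide and touches no stereocentre.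

Step 2
Reactants: 3 (4S)-4-benzyl-3-(3-methylbut-2-enoyl)-1,3-oxazolidin-2-one; 4 1-bromo-3-methylbut-2-ene (prenyl bromide)
Product: 5 (4S)-4-benzyl-3-[(2S)-5-methyl-2-(prop-1-en-2-yl)hex-4-enoyl]-1,3-oxazolidin-2-one
Conditions: NaN(SiMe3)2, THF, −78 °C; then 4, −78 to −40 °C
Reagents that add atoms: none
Why: Evans alkylation in its deconjugative form: γ-deprotonation should give the chelated Z sodium dienolate, which is alkylated at the α-carbon on the face away from the C4 benzyl group, so the auxiliary sets the (2S) centre while the double bond moves out of conjugation to become the isopropenyl group.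

Step 3
Reactants: 5 (4S)-4-benzyl-3-[(2S)-5-methyl-2-(prop-1-en-2-yl)hex-4-enoyl]-1,3-oxazolidin-2-one
Product: 6 (2S)-5-methyl-2-(prop-1-en-2-yl)hex-4-en-1-ol [(S)-lavandulol]
Conditions: LiBH4, MeOH (1 equiv), Et2O, 0 °C
Reagents that add atoms: none
Why: Reductive cleavage of the imide by LiBH4 should give the primary alcohol under conditions that neither epimerise the α-centre nor move the β,γ-double bond, and auxiliary 1 is recovered.

Step 4
Reactants: 6 (2S)-5-methyl-2-(prop-1-en-2-yl)hex-4-en-1-ol
Product: 7 (5S)-5-(iodomethyl)-2,6-dimethylhepta-2,6-diene [(S)-lavandulyl iodide]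
Conditions: I2, PPh3, imidazole, CH2Cl2, 0 °C to rt
Reagents that add atoms: iodine, II
Why: Appel-type iodination replaces the primary hydroxyl by SN2 at CH2, one carbon away from the stereocentre, which keeps its configuration.

Step 5
Reactants: 8 methyl 2,6-difluoro-4-hydroxybenzoate
Product: 9 methyl 2,6-difluoro-4-hydroxy-3-iodobenzoate
Conditions: N-iodosuccinimide (1.0 equiv), CF3CO2H (cat.), MeCN, rt
Reagents that add atoms: N-iodosuccinimide, O=C1CCC(=O)N1I
Why: Electrophilic aromatic iodination ortho to the phenol; the two open positions of the symmetric ring are equivalent, so mono-iodination can give only this regioisomer.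

Step 6
Reactants: 9 methyl 2,6-difluoro-4-hydroxy-3-iodobenzoate
Product: 10 methyl 2,6-difluoro-3-iodo-4-(methoxymethoxy)benzoate
Conditions: MOMCl, i-Pr2NEt, CH2Cl2, 0 °C to rt
Reagents that add atoms: chloromethyl methyl ether, COCCl
Why: O-alkylation of the acidic phenol gives a MOM acetal that should withstand the organozinc, alkoxide, amide-base and hydride steps that follow.

Step 7
Reactants: 7 (5S)-5-(iodomethyl)-2,6-dimethylhepta-2,6-diene; 10 methyl 2,6-difluoro-3-iodo-4-(methoxymethoxy)benzoate
Product: 12 methyl 2,6-difluoro-4-(methoxymethoxy)-3-[(2R)-5-methyl-2-(prop-1-en-2-yl)hex-4-en-1-yl]benzoate, via alkylzinc iodide 11 (not isolated)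
Conditions: 7, Zn dust, LiCl, THF, 40 °C; then 10, Pd(OAc)2 (2 mol %), 2-dicyclohexylphosphino-2',6'-dimethoxybiphenyl (SPhos, 4 mol %), THF, rt to 50 °C
Reagents that add atoms: none
Why: Negishi coupling of the primary alkylzinc iodide with the electron-poor aryl iodide, where the bulky biarylphosphine should favour reductive elimination over β-hydride elimination; the stereocentre is β to the metal and is not touched (its descriptor changes from S to R only because the CH2 now carries an aryl group).

Step 8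
Reactants: 12 methyl 2,6-difluoro-4-(methoxymethoxy)-3-[(2R)-5-methyl-2-(prop-1-en-2-yl)hex-4-en-1-yl]benzoate
Product: 14 2-fluoro-6-methoxy-4-(methoxymethoxy)-3-[(2R)-5-methyl-2-(prop-1-en-2-yl)hex-4-en-1-yl]benzoic acid, via methyl ester 13 (not isolated)
Conditions: NaOMe (1.2 equiv), MeOH/THF, 50 °C; then aq. NaOH, 70 °C; then 1 M HCl to pH 3, 0 °C
Reagents that add atoms: sodium methoxide, [Na+].[O-]C; sodium hydroxide, [Na+].[OH-]
Why: SNAr by methoxide at the ester-activated C6–F should be favoured over C2–F, which is flanked by the ester and the branched side-chain CH2, and the new methoxy group slows a second substitution; saponification in the same pot then frees the acid.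

Step 9
Reactants: 15 1-(4-hydroxy-2-methoxyphenyl)ethan-1-one
Product: 16 1-[2-methoxy-4-(methoxymethoxy)phenyl]ethan-1-one
Conditions: MOMCl, i-Pr2NEt, CH2Cl2, 0 °C to rt
Reagents that add atoms: chloromethyl methyl ether, COCCl
Why: MOM protection of the phenol ensures that only the methyl ketone is deprotonated and acylated in step 10.

Step 10
Reactants: 14 2-fluoro-6-methoxy-4-(methoxymethoxy)-3-[(2R)-5-methyl-2-(prop-1-en-2-yl)hex-4-en-1-yl]benzoic acid; 16 1-[2-methoxy-4-(methoxymethoxy)phenyl]ethan-1-one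
Product: 19 5-methoxy-7-(methoxymethoxy)-2-[2-methoxy-4-(methoxymethoxy)phenyl]-8-[(2R)-5-methyl-2-(prop-1-en-2-yl)hex-4-en-1-yl]-4H-chromen-4-one, via acyl chloride 17 (not isolated), via 1,3-diketone 18 (not isolated)
Conditions: 14, 1-chloro-N,N,2-trimethylprop-1-en-1-amine, CH2Cl2, 0 °C to rt, evaporate; 16, LiN(SiMe3)2 (2.2 equiv), THF, −78 °C, add 17, −78 °C to rt; then DMF, 90 °C
Reagents that add atoms: none
Why: The lithium enolate of 16 attacks acyl chloride 17 at carbon (Claisen-type C-acylation) to form C3–C4, and the second equivalent of base converts diketone 18 into its diketonate. On heating in DMF the enolate oxygen on C2 adds to the fluorine-bearing carbon C8a and fluoride leaves (addition–elimination SNAr through a Meisenheimer intermediate stabilised by the ortho C4 carbonyl), which forms O1–C8a and closes ring C in the 6-exo-trig mode. The closest known reaction type is the acylation/SNAr cyclisation of 2-fluorobenzoyl chlorides with ketone enolates to chromones and flavones, the oxygen counterpart of the Grohe–Heitzer quinolone synthesis, which tolerates a substituent next to the displaced fluorine. No stereocentre is formed (C2 is sp2 in 19 and is set in step 11) and the side-chain centre is not touched. The step needs C- over O-acylation, which the lithium counter-ion and the excess enolate (returning any enol ester to the diketonate) should secure, and displacement of fluoride and not of the C5 methoxy group, which the far better nucleofugality of fluoride in SNAr should secure; the C5 and C7 oxygens sit meta to C8a and do not deactivate it.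

Step 11
Reactants: 19 5-methoxy-7-(methoxymethoxy)-2-[2-methoxy-4-(methoxymethoxy)phenyl]-8-[(2R)-5-methyl-2-(prop-1-en-2-yl)hex-4-en-1-yl]-4H-chromen-4-one
Product: 21 (2S)-5-methoxy-7-(methoxymethoxy)-2-[2-methoxy-4-(methoxymethoxy)phenyl]-8-[(2R)-5-methyl-2-(prop-1-en-2-yl)hex-4-en-1-yl]-2,3-dihydro-4H-chromen-4-one, via silyl enol ether 20 (not isolated)
Conditions: Cu(OAc)2 (5 mol %), (S)-DTBM-SEGPHOS (5.5 mol %), (EtO)2MeSiH (3 equiv), toluene, 0 °C to rt; then aq. citric acid, THF, 0 °C
Reagents that add atoms: none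
Why: Copper hydride catalysed asymmetric conjugate reduction, known for chromones: the chiral bisphosphine copper hydride adds hydride to one face of C2 (catalyst control sets 2S), the enolate is held as silyl enol ether 20, which shields C4 from over-reduction and blocks ring opening, the isolated side-chain alkenes should not react, and mild acid then frees the ketone.

Step 12
Reactants: 21 (2S)-5-methoxy-7-(methoxymethoxy)-2-[2-methoxy-4-(methoxymethoxy)phenyl]-8-[(2R)-5-methyl-2-(prop-1-en-2-yl)hex-4-en-1-yl]-2,3-dihydro-4H-chromen-4-one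
Product: 23 (2S)-2'-methoxykurarinone [(2S)-7-hydroxy-2-(4-hydroxy-2-methoxyphenyl)-5-methoxy-8-[(2R)-5-methyl-2-(prop-1-en-2-yl)hex-4-en-1-yl]-2,3-dihydro-4H-chromen-4-one], via bis(trimethylsilyl) ether 22 (not isolated)
Conditions: Me3SiOTf, 2,2'-bipyridyl, MeCN, 0 °C to rt; then H2O, rt
Reagents that add atoms: none
Why: Me3SiOTf with 2,2'-bipyridyl turns aryl MOM ethers into aryl silyl ethers under buffered, non-protic conditions and water then frees both phenols, which avoids the protic acid that could add the C7 phenol to the isopropenyl group or open ring C; no stereocentre is involved.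

**Compound list**

1 | (4S)-4-benzyl-1,3-oxazolidin-2-one | O=C1N[C@@H](Cc2ccccc2)CO1 | starting material
2 | 3-methylbut-2-enoyl chloride | CC(C)=CC(=O)Cl | starting material
3 | (4S)-4-benzyl-3-(3-methylbut-2-enoyl)-1,3-oxazolidin-2-one | CC(C)=CC(=O)N1[C@@H](Cc2ccccc2)COC1=O | intermediate
4 | 1-bromo-3-methylbut-2-ene | CC(C)=CCBr | starting material
5 | (4S)-4-benzyl-3-[(2S)-5-methyl-2-(prop-1-en-2-yl)hex-4-enoyl]-1,3-oxazolidin-2-one | C=C(C)[C@H](CC=C(C)C)C(=O)N1[C@@H](Cc2ccccc2)COC1=O | intermediate
6 | (2S)-5-methyl-2-(prop-1-en-2-yl)hex-4-en-1-ol, (S)-lavandulol | C=C(C)[C@H](CC=C(C)C)CO | intermediate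
7 | (5S)-5-(iodomethyl)-2,6-dimethylhepta-2,6-diene, (S)-lavandulyl iodide | C=C(C)[C@H](CC=C(C)C)CI | intermediate
8 | methyl 2,6-difluoro-4-hydroxybenzoate | COC(=O)c1c(F)cc(O)cc1F | starting material
9 | methyl 2,6-difluoro-4-hydroxy-3-iodobenzoate | COC(=O)c1c(F)cc(O)c(I)c1F | intermediate
10 | methyl 2,6-difluoro-3-iodo-4-(methoxymethoxy)benzoate | COC(=O)c1c(F)cc(OCOC)c(I)c1F | intermediate
11 | [(2S)-5-methyl-2-(prop-1-en-2-yl)hex-4-en-1-yl]zinc iodide | C=C(C)[C@H](CC=C(C)C)C[Zn]I | intermediate
12 | methyl 2,6-difluoro-4-(methoxymethoxy)-3-[(2R)-5-methyl-2-(prop-1-en-2-yl)hex-4-en-1-yl]benzoate | C=C(C)[C@H](CC=C(C)C)Cc1c(OCOC)cc(F)c(C(=O)OC)c1F | intermediate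
13 | methyl 2-fluoro-6-methoxy-4-(methoxymethoxy)-3-[(2R)-5-methyl-2-(prop-1-en-2-yl)hex-4-en-1-yl]benzoate | C=C(C)[C@H](CC=C(C)C)Cc1c(OCOC)cc(OC)c(C(=O)OC)c1F | intermediate
14 | 2-fluoro-6-methoxy-4-(methoxymethoxy)-3-[(2R)-5-methyl-2-(prop-1-en-2-yl)hex-4-en-1-yl]benzoic acid | C=C(C)[C@H](CC=C(C)C)Cc1c(OCOC)cc(OC)c(C(=O)O)c1F | intermediate
15 | 1-(4-hydroxy-2-methoxyphenyl)ethan-1-one | CC(=O)c1ccc(O)cc1OC | starting material
16 | 1-[2-methoxy-4-(methoxymethoxy)phenyl]ethan-1-one | CC(=O)c1ccc(OCOC)cc1OC | intermediate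
17 | 2-fluoro-6-methoxy-4-(methoxymethoxy)-3-[(2R)-5-methyl-2-(prop-1-en-2-yl)hex-4-en-1-yl]benzoyl chloride | C=C(C)[C@H](CC=C(C)C)Cc1c(OCOC)cc(OC)c(C(=O)Cl)c1F | intermediate
18 | 1-{2-fluoro-6-methoxy-4-(methoxymethoxy)-3-[(2R)-5-methyl-2-(prop-1-en-2-yl)hex-4-en-1-yl]phenyl}-3-[2-methoxy-4-(methoxymethoxy)phenyl]propane-1,3-dione | C=C(C)[C@H](CC=C(C)C)Cc1c(OCOC)cc(OC)c(C(=O)CC(=O)c2ccc(OCOC)cc2OC)c1F | intermediate
19 | 5-methoxy-7-(methoxymethoxy)-2-[2-methoxy-4-(methoxymethoxy)phenyl]-8-[(2R)-5-methyl-2-(prop-1-en-2-yl)hex-4-en-1-yl]-4H-chromen-4-one | C=C(C)[C@H](CC=C(C)C)Cc1c(OCOC)cc(OC)c2c1OC(c1ccc(OCOC)cc1OC)=CC2=O | intermediate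
20 | (2S)-4-[diethoxy(methyl)silyloxy]-5-methoxy-7-(methoxymethoxy)-2-[2-methoxy-4-(methoxymethoxy)phenyl]-8-[(2R)-5-methyl-2-(prop-1-en-2-yl)hex-4-en-1-yl]-2H-chromene | C=C(C)[C@H](CC=C(C)C)Cc1c(OCOC)cc(OC)c2c1O[C@H](c1ccc(OCOC)cc1OC)C=C2O[Si](C)(OCC)OCC | intermediate
21 | (2S)-5-methoxy-7-(methoxymethoxy)-2-[2-methoxy-4-(methoxymethoxy)phenyl]-8-[(2R)-5-methyl-2-(prop-1-en-2-yl)hex-4-en-1-yl]-2,3-dihydro-4H-chromen-4-one | C=C(C)[C@H](CC=C(C)C)Cc1c(OCOC)cc(OC)c2c1O[C@H](c1ccc(OCOC)cc1OC)CC2=O | intermediate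
22 | (2S)-5-methoxy-2-[2-methoxy-4-(trimethylsilyloxy)phenyl]-8-[(2R)-5-methyl-2-(prop-1-en-2-yl)hex-4-en-1-yl]-7-(trimethylsilyloxy)-2,3-dihydro-4H-chromen-4-one | C=C(C)[C@H](CC=C(C)C)Cc1c(O[Si](C)(C)C)cc(OC)c2c1O[C@H](c1ccc(O[Si](C)(C)C)cc1OC)CC2=O | intermediate
23 | (2S)-2'-methoxykurarinone, (2S)-7-hydroxy-2-(4-hydroxy-2-methoxyphenyl)-5-methoxy-8-[(2R)-5-methyl-2-(prop-1-en-2-yl)hex-4-en-1-yl]-2,3-dihydro-4H-chromen-4-one | C=C(C)[C@H](CC=C(C)C)Cc1c(O)cc(OC)c2c1O[C@H](c1ccc(O)cc1OC)CC2=O | target

**Step count**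

Total: 12 steps. Longest linear sequence: 9 steps (steps 1, 2, 3, 4, 7, 8, 10, 11, 12).

**Steps most likely to fail**

1. Step 11. What may go wrong: hydride transfer to C2 may be slow because this carbon carries two donors (O1 and the ortho-substituted B ring), 1,2-reduction at C4 may compete, and the discrimination between the two faces of C2 may be poor. Fallback, setting out from 19 and coming back at 21: a reagent-controlled 1,4-reduction with LiBH(s-Bu)3 in THF at −78 °C should give 21 together with its C2 epimer, (2R)-5-methoxy-7-(methoxymethoxy)-2-[2-methoxy-4-(methoxymethoxy)phenyl]-8-[(2R)-5-methyl-2-(prop-1-en-2-yl)hex-4-en-1-yl]-2,3-dihydro-4H-chromen-4-one F1. Because the side-chain centre is fixed, the two are diastereomers and would be separated by preparative HPLC. F1 would be recycled by base-mediated ring opening and ring closure (retro-oxa-Michael/oxa-Michael, NaOAc, EtOH, reflux) and separated again.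

2. Step 10. What may go wrong: acylation at the doubly ortho-substituted acyl chloride may stall or go to oxygen, and ring closure may be slow because the fluorine-bearing carbon is shielded by the neighbouring side-chain CH2. Fallback, setting out from 17 (made from 14 as in step 10) and coming back at 18 and then 19: the polarity of the Claisen step is reversed so that the diketone is made through C2–C3. Me2CuLi (Et2O, −78 °C) should turn 17 into 1-{2-fluoro-6-methoxy-4-(methoxymethoxy)-3-[(2R)-5-methyl-2-(prop-1-en-2-yl)hex-4-en-1-yl]phenyl}ethan-1-one F2. The sodium enolate of F2 (NaH, THF, 60 °C) would be acylated in a crossed Claisen condensation by the unhindered methyl 2-methoxy-4-(methoxymethoxy)benzoate F3, made from purchased methyl 4-hydroxy-2-methoxybenzoate with MOMCl and i-Pr2NEt. This gives 18, now isolated, and the ring closure would be run on its own (Cs2CO3, DMF, 90 °C) to 19.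

3. Step 8. What may go wrong: regiocontrol may be lost in the SNAr, with methoxide attacking the fluoride next to the side chain or both fluorides. Fallback, setting out from 8 and coming back at 13: the methoxy group is placed while the ring is still symmetric. MOMCl and i-Pr2NEt give methyl 2,6-difluoro-4-(methoxymethoxy)benzoate F4, and NaOMe in MeOH can then give only methyl 2-fluoro-6-methoxy-4-(methoxymethoxy)benzoate F5. Deprotonation with (2,2,6,6-tetramethylpiperidyl)MgCl·LiCl (THF, −40 to 0 °C) should occur at the most acidic ring C–H, between fluorine and the MOM ether, to give [2-fluoro-4-methoxy-3-(methoxycarbonyl)-6-(methoxymethoxy)phenyl]magnesium chloride F6. Iodine then gives methyl 2-fluoro-3-iodo-6-methoxy-4-(methoxymethoxy)benzoate F7. Negishi coupling of F7 with 11 under the conditions of step 7 gives 13, which is saponified as in step 8.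

**Further compounds**

F1 | step 11 | (2R)-5-methoxy-7-(methoxymethoxy)-2-[2-methoxy-4-(methoxymethoxy)phenyl]-8-[(2R)-5-methyl-2-(prop-1-en-2-yl)hex-4-en-1-yl]-2,3-dihydro-4H-chromen-4-one | C=C(C)[C@H](CC=C(C)C)Cc1c(OCOC)cc(OC)c2c1O[C@@H](c1ccc(OCOC)cc1OC)CC2=O
F2 | step 10 | 1-{2-fluoro-6-methoxy-4-(methoxymethoxy)-3-[(2R)-5-methyl-2-(prop-1-en-2-yl)hex-4-en-1-yl]phenyl}ethan-1-one | C=C(C)[C@H](CC=C(C)C)Cc1c(OCOC)cc(OC)c(C(C)=O)c1F
F3 | step 10 | methyl 2-methoxy-4-(methoxymethoxy)benzoate | COC(=O)c1ccc(OCOC)cc1OC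
F4 | step 8 | methyl 2,6-difluoro-4-(methoxymethoxy)benzoate | COC(=O)c1c(F)cc(OCOC)cc1F
F5 | step 8 | methyl 2-fluoro-6-methoxy-4-(methoxymethoxy)benzoate | COC(=O)c1c(F)cc(OCOC)cc1OC
F6 | step 8 | [2-fluoro-4-methoxy-3-(methoxycarbonyl)-6-(methoxymethoxy)phenyl]magnesium chloride | COC(=O)c1c(OC)cc(OCOC)c([Mg]Cl)c1F
F7 | step 8 | methyl 2-fluoro-3-iodo-6-methoxy-4-(methoxymethoxy)benzoate | COC(=O)c1c(OC)cc(OCOC)c(I)c1F
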